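## Retrosynthetic overview

1. Target 45 is reached from bicyclic ketone 39 by functional-group steps only: sulfoxide elimination to the C4 methylidene, deprotection, oxirane closure and acetylation.
2. 39 comes from the acyclic enoyl selenoester 38 by one radical cascade that forms C7a–C3a (cyclohexane ring, first) and C3–C2 (cyclopentanone ring, second).
3. Enabling feature: in the cyclopentanone ring, the ketone carbon C2, C1 and the ring-fusion carbon C7a form a C(=O)–C–C triad, and C3/C3a are two adjacent sp3 carbons opposite to it. The ring is therefore the [3+2] sum of an α,β-unsaturated acyl (α-ketenyl) radical and a vinyl group, and the cyclohexane ring C3a–C4–C5–C6–C7–C7a is the tether between them.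
4. 38 comes from aldehyde 29 and ester 21 (aldol/dehydration); 29 from imide 18 and aldehyde 11 (Evans syn-aldol, sets C7 and C6); 11 from crotonyl imide 3 and 2,2-dimethoxyacetaldehyde (Evans syn-aldol, sets C4 and C5).
5. Chiral pool: the oxirane carbon from (S)-citramalic acid, the acetoxyethyl carbinol from ethyl (S)-3-hydroxybutanoate, and (R)-2-methylbutanoic acid. Ring order: cyclohexane, then cyclopentanone (same step), oxirane last.

Key step: step 25

Remark on numbering: all intermediates use the indanone locants of the target. C1 is the CH bearing the acetoxyethyl group, C2 the ketone, C3 the ring CH2, C3a and C7a the ring-fusion carbons, C4 the methylidene carbon, C5 the carbon bearing the 2-methylbutanoate, C6 the carbon bearing the 3-methylpentenoate, and C7 the carbon bearing the oxirane.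

Remark on the chemistry: 2,2-dimethoxyacetaldehyde is bought as its aqueous solution and dried before use. Enoate 33 is written as the (2E) isomer expected from the elimination; its geometry has no bearing on step 25, because both isomers give the same delocalised radical.

## Route

Step 1
Reactants: 1 (4R)-4-benzyl-1,3-oxazolidin-2-one; 2 (2E)-but-2-enoic anhydride
Product: 3 (4R)-4-benzyl-3-[(2E)-but-2-enoyl]-1,3-oxazolidin-2-one
Conditions: Et3N, LiCl, THF, rt
Reagents that add atoms: none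
Why: N-acylation of the LiCl-activated oxazolidinone by the symmetric anhydride under mild amine base, with no stereocentre touched.

Step 2
Reactants: 3 crotonyl imide; 4 2,2-dimethoxyacetaldehyde
Product: 6 (4R)-4-benzyl-3-[(2R,3R)-2-ethenyl-3-hydroxy-4,4-dimethoxybutanoyl]-1,3-oxazolidin-2-one, via boron dienolate 5 (not isolated)
Conditions: Bu2BOTf, Et3N, CH2Cl2, −78 → 0 °C; then 4, −78 → 0 °C; pH 7 buffer, MeOH, H2O2, 0 °C
Reagents that add atoms: dibutylboryl trifluoromethanesulfonate, CCCCB(CCCC)OS(=O)(=O)C(F)(F)F (boron and butyl groups in 5 only)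
Why: Evans syn-aldol reaction in which the Z(O)-boron dienolate reacts at its α-carbon through a Zimmerman–Traxler chair, the (R)-benzyl auxiliary setting the future C4 and C5 as the 2R,3R pair.

Step 3
Reactants: 6 aldol imide
Product: 7 (2S,3R)-2-ethenyl-4,4-dimethoxybutane-1,3-diol
Conditions: LiBH4, MeOH (1 equiv), THF, 0 °C
Reagents that add atoms: none
Why: Reductive cleavage of the imide gives the primary alcohol and returns the auxiliary, while the acetal and both stereocentres are untouched.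

Step 4
Reactants: 7 diol
Product: 8 (2R,3R)-1,1-dimethoxy-3-[(phenylsulfanyl)methyl]pent-4-en-2-ol
Conditions: PhSSPh, Bu3P, pyridine, rt
Reagents that add atoms: diphenyl disulfide, c1ccc(SSc2ccccc2)cc1
Why: Phosphine/disulfide redox condensation (Hata reaction) substitutes only the unhindered primary alkoxyphosphonium centre, installing the phenyl sulfide that later becomes the C4 methylidene.

Step 5
Reactants: 8 sulfide alcohol; 9 (2R)-2-methylbutanoic acid
Product: 10 (2R,3R)-1,1-dimethoxy-3-[(phenylsulfanyl)methyl]pent-4-en-2-yl (2R)-2-methylbutanoate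
Conditions: DCC, DMAP (cat.), CH2Cl2, 0 °C → rt
Reagents that add atoms: none
Why: Steglich esterification of the secondary alcohol, which does not pass through a ketene and so should keep the α-stereocentre of the acid.

Step 6
Reactants: 10 acetal ester
Product: 11 (2R,3R)-1-oxo-3-[(phenylsulfanyl)methyl]pent-4-en-2-yl (2R)-2-methylbutanoate
Conditions: TFA/H2O (1:1), CHCl3, 0 °C
Reagents that add atoms: water, O
Why: Acid-catalysed acetal hydrolysis to which ester, sulfide and terminal alkene are inert; the α-acyloxy aldehyde is used at once to avoid epimerisation.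

Step 7
Reactants: 12 (2S)-2-hydroxy-2-methylbutanedioic acid ((S)-citramalic acid)
Product: 13 (2S)-2-methylbutane-1,2,4-triol
Conditions: BH3·SMe2, B(OMe)3, THF, 0 °C → rt; then MeOH
Reagents that add atoms: none
Why: Borane reduction of both carboxylic acids to primary alcohols leaves the tertiary carbinol stereocentre, the future oxirane carbon, untouched.

Step 8
Reactants: 13 triol
Product: 14 2-[(4S)-2,2,4-trimethyl-1,3-dioxolan-4-yl]ethan-1-ol
Conditions: 2,2-dimethoxypropane, acetone, p-TsOH (cat.), rt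
Reagents that add atoms: 2,2-dimethoxypropane, COC(C)(C)OC
Why: Acid-catalysed transacetalisation under thermodynamic control favours the five-membered dioxolane across the vicinal tertiary/primary diol and leaves the remote primary hydroxyl free.

Step 9
Reactants: 14 acetonide alcohol
Product: 15 [(4S)-2,2,4-trimethyl-1,3-dioxolan-4-yl]acetic acid
Conditions: TEMPO (cat.), PhI(OAc)2, NaHCO3, MeCN/H2O, rt
Reagents that add atoms: water, O
Why: Nitroxyl-catalysed oxidation of the primary alcohol through the aldehyde hydrate to the acid under buffered conditions that spare the acetonide.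

Step 10
Reactants: 15 dioxolanylacetic acid; 16 (4S)-4-benzyl-1,3-oxazolidin-2-one
Product: 18 (4S)-4-benzyl-3-{[(4S)-2,2,4-trimethyl-1,3-dioxolan-4-yl]acetyl}-1,3-oxazolidin-2-one, via mixed pivalic anhydride 17 (not isolated)
Conditions: PivCl, Et3N, THF, −20 °C; then 16, LiCl, −20 °C → rt
Reagents that add atoms: pivaloyl chloride, CC(C)(C)C(=O)Cl (in 17 only)
Why: N-acylation of the oxazolidinone by the mixed anhydride at its less hindered carbonyl.

Step 11
Reactants: 19 ethyl (3S)-3-hydroxybutanoate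
Product: 20 prop-2-en-1-yl (3S)-3-hydroxybutanoate
Conditions: allyl alcohol (solvent), Ti(OiPr)4 (cat.), 80 °C
Reagents that add atoms: prop-2-en-1-ol, C=CCO
Why: Titanate-catalysed transesterification under neutral conditions, which avoids β-elimination and leaves the carbinol centre untouched.

Step 12
Reactants: 20 allyl hydroxy ester
Product: 21 prop-2-en-1-yl (3S)-3-{[tert-butyl(dimethyl)silyl]oxy}butanoate
Conditions: TBSCl, imidazole, DMF, rt
Reagents that add atoms: tert-butyl(chloro)dimethylsilane, CC(C)(C)[Si](C)(C)Cl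
Why: Standard silylation of the secondary alcohol.

Step 13
Reactants: 22 ethyl pent-2-ynoate
Product: 23 ethyl (2Z)-3-methylpent-2-enoate
Conditions: Me2CuLi (from MeLi and CuI), THF, −78 °C; MeOH then aq. NH4Cl, −78 °C
Reagents that add atoms: lithium dimethylcuprate, [Li+].C[Cu-]C
Why: syn-Carbocupration of the ynoate (Gilman conjugate addition) and low-temperature protonation with retention place methyl cis to hydrogen, so ethyl is cis to the ester (Z).

Step 14
Reactants: 23 (Z)-enoate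
Product: 24 (2Z)-3-methylpent-2-enoic acid
Conditions: LiOH, THF/H2O, rt; then aq. HCl
Reagents that add atoms: lithium hydroxide, [Li+].[OH-]
Why: Saponification, in which the fully substituted β-carbon resists addition–elimination so the alkene geometry should be kept.

Step 15
Reactants: 18 dioxolanylacetyl imide; 11 α-acyloxy aldehyde
Product: 26 syn-aldol imide (3R,4R,5S,6R)-7-[(4S)-4-benzyl-2-oxo-1,3-oxazolidin-3-yl]-5-hydroxy-7-oxo-3-[(phenylsulfanyl)methyl]-6-[(4S)-2,2,4-trimethyl-1,3-dioxolan-4-yl]hept-1-en-4-yl (2R)-2-methylbutanoate, via boron enolate 25 (not isolated)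
Conditions: 18, Bu2BOTf, iPr2NEt, CH2Cl2, −78 → 0 °C; then 11, −78 → −20 °C; pH 7 buffer, MeOH (no peroxide)
Reagents that add atoms: dibutylboryl trifluoromethanesulfonate, CCCCB(CCCC)OS(=O)(=O)C(F)(F)F (boron and butyl groups in 25 only)
Why: Evans syn-aldol reaction through a Zimmerman–Traxler chair in which the (S)-auxiliary sets C7 and C6; the required C5/C6 anti relation is also the polar Felkin–Anh sense of addition to the α-acyloxy aldehyde, so reagent and substrate control are matched.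

Step 16
Reactants: 26 aldol imide
Product: 27 C6 triethylsilyl ether of 26
Conditions: TESOTf, 2,6-lutidine, CH2Cl2, −78 °C
Reagents that add atoms: triethylsilyl trifluoromethanesulfonate, CC[Si](CC)(CC)OS(=O)(=O)C(F)(F)F
Why: Silylation of the hindered secondary alcohol with the silyl triflate, which blocks β-elimination and retro-aldol in the steps that follow.

Step 17
Reactants: 27 silylated imide
Product: 28 (3R,4R,5S,6R)-7-hydroxy-3-[(phenylsulfanyl)methyl]-5-[(triethylsilyl)oxy]-6-[(4S)-2,2,4-trimethyl-1,3-dioxolan-4-yl]hept-1-en-4-yl (2R)-2-methylbutanoate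
Conditions: LiBH4, MeOH (1 equiv), Et2O, 0 °C
Reagents that add atoms: none
Why: Reductive removal of the auxiliary, the activated imide being reduced much faster than the hindered secondary ester.

Step 18
Reactants: 28 primary alcohol
Product: 29 (3R,4R,5S,6R)-7-oxo-3-[(phenylsulfanyl)methyl]-5-[(triethylsilyl)oxy]-6-[(4S)-2,2,4-trimethyl-1,3-dioxolan-4-yl]hept-1-en-4-yl (2R)-2-methylbutanoate
Conditions: Dess–Martin periodinane, NaHCO3, CH2Cl2, 0 °C → rt
Reagents that add atoms: none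
Why: Dess–Martin oxidation under buffered conditions, which tolerates the sulfide and should not epimerise the α-stereocentre (C7).

Step 19
Reactants: 29 aldehyde; 21 allyl silyloxybutanoate
Product: 31 β-hydroxy ester (mixture of epimers at the two new centres), via lithium enolate 30 (not isolated)
Conditions: 21, LDA, THF, −78 °C; then 29, −78 °C; aq. NH4Cl
Reagents that add atoms: lithium diisopropylamide, [Li+].CC(C)[N-]C(C)C (lithium in 30 only)
Why: Aldol addition of the lithium ester enolate to the aldehyde at low temperature; the two new stereocentres need no control because both become sp2 in step 20.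

Step 20
Reactants: 31 β-hydroxy ester
Product: 33 prop-2-en-1-yl (2E,4R,5S,6R,7R)-2-[(1S)-1-{[tert-butyl(dimethyl)silyl]oxy}ethyl]-6-{[(2R)-2-methylbutanoyl]oxy}-7-[(phenylsulfanyl)methyl]-5-[(triethylsilyl)oxy]-4-[(4S)-2,2,4-trimethyl-1,3-dioxolan-4-yl]nona-2,8-dienoate, via mesylate 32 (not isolated)
Conditions: MsCl, Et3N, CH2Cl2, 0 °C; then DBU, rt
Reagents that add atoms: methanesulfonyl chloride, CS(=O)(=O)Cl (in 32 only)
Why: Mesylation followed by E1cB elimination gives the conjugated trisubstituted enoate, the mesylate being lost in preference to the silyloxy group.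

Step 21
Reactants: 33 bis-silyl enoate
Product: 34 C6 alcohol (5-hydroxy analogue of 33)
Conditions: HF·pyridine, pyridine, THF, 0 °C
Reagents that add atoms: none
Why: Selective desilylation, the secondary triethylsilyl ether being far more labile to buffered fluoride than the secondary TBS ether or the acetonide; in the (2E) ester the hydroxyl cannot lactonise on to C2's carboxyl.

Step 22
Reactants: 34 C6 alcohol; 24 (2Z)-3-methylpent-2-enoic acid
Product: 36 C6 (2Z)-3-methylpent-2-enoate of 34, via mixed anhydride 35 (not isolated)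
Conditions: 24, 2,4,6-Cl3C6H2COCl, Et3N, THF, rt; then 34, DMAP, toluene, rt → 40 °C
Reagents that add atoms: 2,4,6-trichlorobenzoyl chloride, O=C(Cl)c1c(Cl)cc(Cl)cc1Cl (in 35 only)
Why: Yamaguchi esterification, suited to hindered secondary alcohols and expected to keep the Z geometry of the β,β-disubstituted acyl group.

Step 23
Reactants: 36 triester
Product: 37 (2E)-nona-2,8-dienoic acid (free acid of 36)
Conditions: Pd(PPh3)4 (cat.), morpholine, THF, rt
Reagents that add atoms: none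
Why: Tsuji–Trost deallylation by allyl transfer to morpholine cleaves only the allyl ester, as no other ester is allylic at this stage.

Step 24
Reactants: 37 enoic acid
Product: 38 Se-phenyl selenoester of 37
Conditions: PhSeSePh, Bu3P, CH2Cl2, rt
Reagents that add atoms: diphenyl diselenide, c1ccc([Se][Se]c2ccccc2)cc1
Why: Phosphine/diselenide redox condensation through the acyloxyphosphonium ion, which the selenolate attacks at the acyl carbon.

Step 25
Reactants: 38 enoyl selenoester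
Product: 39 (1R,3aS,4R,5R,6S,7R,7aS)-1-[(1S)-1-{[tert-butyl(dimethyl)silyl]oxy}ethyl]-5-{[(2R)-2-methylbutanoyl]oxy}-2-oxo-4-[(phenylsulfanyl)methyl]-7-[(4S)-2,2,4-trimethyl-1,3-dioxolan-4-yl]octahydro-1H-inden-6-yl (2Z)-3-methylpent-2-enoate
Conditions: Bu3SnH (slow addition by syringe pump), AIBN (cat.), PhH (0.003 M), 80 °C
Reagents that add atoms: none
Why: Bu3Sn• abstracts the PhSe group to give the α,β-unsaturated acyl radical, which reacts through its α-ketenyl form centred on C7a: C7a adds to the internal vinyl carbon C3a in a 6-exo-trig closure (cyclohexane ring), the resulting primary radical at C3 adds to the central ketene carbon C2 in a 5-exo closure (cyclopentanone ring), and the α-keto radical at C1 is reduced by Bu3SnH. The closest known reaction type is the tandem cyclisation of enoyl selenoester-derived acyl/α-ketenyl radicals on to pendant alkenes to give fused cyclopentanones. C7a and C3a should be set in a chair-like 6-exo transition state that keeps the dioxolanyl group (C7), the C6 ester and the CH2SPh group (C4) equatorial and the C5 ester axial; the axial C5 ester disfavours an axial vinyl terminus at C3a, so both forming ring bonds are equatorial and the fusion is trans. C1 should be set by hydrogen-atom transfer anti to the axial C7a–H (axial delivery, the other trajectory being hindered by the peri dioxolane), placing the silyloxyethyl group pseudo-equatorial and trans to the C7a–C7 bond. The step needs the 6-exo closure to outrun direct reduction of the acyl radical and any attack on the enoate ester; this is secured by slow stannane addition at high dilution, by the four substituents on the tether, and by the low reactivity of the electron-poor β,β-disubstituted enoate across an ester tether.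

Step 26
Reactants: 39 bicyclic sulfide
Product: 41 (1R,3aS,5R,6S,7R,7aS)-1-[(1S)-1-{[tert-butyl(dimethyl)silyl]oxy}ethyl]-4-methylidene-5-{[(2R)-2-methylbutanoyl]oxy}-2-oxo-7-[(4S)-2,2,4-trimethyl-1,3-dioxolan-4-yl]octahydro-1H-inden-6-yl (2Z)-3-methylpent-2-enoate, via sulfoxide 40 (not isolated)
Conditions: mCPBA (1 equiv), CH2Cl2, −78 °C; then NaHCO3, toluene, 110 °C
Reagents that add atoms: 3-chloroperoxybenzoic acid, O=C(OO)c1cccc(Cl)c1 (oxygen in 40 only)
Why: Chemoselective sulfide oxidation and thermal syn-elimination of the sulfoxide, whose only β-hydrogen is on C4, so only the exocyclic alkene can form.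

Step 27
Reactants: 41 methylidene ketone
Product: 42 triol (1R,3aS,5R,6S,7R,7aS)-7-[(2S)-1,2-dihydroxypropan-2-yl]-1-[(1S)-1-hydroxyethyl]-4-methylidene-5-{[(2R)-2-methylbutanoyl]oxy}-2-oxooctahydro-1H-inden-6-yl (2Z)-3-methylpent-2-enoate
Conditions: aq. HF (48%), MeCN, 0 °C → rt
Reagents that add atoms: none
Why: Global acidic cleavage of the TBS ether and the acetonide under conditions mild enough for the esters and the allylic C5 ester.

Step 28
Reactants: 42 triol
Product: 44 hydroxy epoxide (1R,3aS,5R,6S,7R,7aS)-1-[(1S)-1-hydroxyethyl]-4-methylidene-5-{[(2R)-2-methylbutanoyl]oxy}-7-[(2S)-2-methyloxiran-2-yl]-2-oxooctahydro-1H-inden-6-yl (2Z)-3-methylpent-2-enoate, via tosylate 43 (not isolated)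
Conditions: TsCl, Et3N, Bu2SnO (cat.), CH2Cl2, 0 °C → rt; then DBU, rt
Reagents that add atoms: 4-methylbenzenesulfonyl chloride, Cc1ccc(S(=O)(=O)Cl)cc1 (in 43 only)
Why: Stannylene-mediated sulfonylation selective for the primary hydroxyl of the 1,2-diol, then intramolecular Williamson closure (3-exo-tet) by the tertiary oxygen, whose carbon keeps its configuration.

Step 29
Reactants: 44 hydroxy epoxide
Product: 45 target, (1S)-1-[(1R,3aS,5R,6S,7R,7aS)-4-methylidene-5-{[(2R)-2-methylbutanoyl]oxy}-6-{[(2Z)-3-methylpent-2-enoyl]oxy}-7-[(2S)-2-methyloxiran-2-yl]-2-oxooctahydro-1H-inden-1-yl]ethyl acetate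
Conditions: Ac2O, pyridine, DMAP (cat.), CH2Cl2, 0 °C
Reagents that add atoms: acetic anhydride, CC(=O)OC(C)=O
Why: Acetylation of the remaining secondary alcohol under mild amine conditions, done last because the β-acetoxy ketone is the most base-sensitive unit of the target.

## Compound list

1 | (4R)-4-benzyl-1,3-oxazolidin-2-one | O=C1N[C@H](Cc2ccccc2)CO1 | starting material
2 | (2E)-but-2-enoic anhydride | C/C=C/C(=O)OC(=O)/C=C/C | starting material
3 | (4R)-4-benzyl-3-[(2E)-but-2-enoyl]-1,3-oxazolidin-2-one | C/C=C/C(=O)N1[C@H](Cc2ccccc2)COC1=O | intermediate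
4 | 2,2-dimethoxyacetaldehyde | COC(OC)C=O | starting material
5 | dibutylboron Z(O)-dienolate of 3 | CCCCB(CCCC)O/C(=C\C=C)N1[C@H](Cc2ccccc2)COC1=O | intermediate
6 | (4R)-4-benzyl-3-[(2R,3R)-2-ethenyl-3-hydroxy-4,4-dimethoxybutanoyl]-1,3-oxazolidin-2-one | C=C[C@@H](C(=O)N1[C@H](Cc2ccccc2)COC1=O)[C@@H](O)C(OC)OC | intermediate
7 | (2S,3R)-2-ethenyl-4,4-dimethoxybutane-1,3-diol | C=C[C@@H](CO)[C@@H](O)C(OC)OC | intermediate
8 | (2R,3R)-1,1-dimethoxy-3-[(phenylsulfanyl)methyl]pent-4-en-2-ol | C=C[C@@H](CSc1ccccc1)[C@@H](O)C(OC)OC | intermediate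
9 | (2R)-2-methylbutanoic acid | CC[C@@H](C)C(=O)O | starting material
10 | (2R,3R)-1,1-dimethoxy-3-[(phenylsulfanyl)methyl]pent-4-en-2-yl (2R)-2-methylbutanoate | C=C[C@@H](CSc1ccccc1)[C@@H](OC(=O)[C@H](C)CC)C(OC)OC | intermediate
11 | (2R,3R)-1-oxo-3-[(phenylsulfanyl)methyl]pent-4-en-2-yl (2R)-2-methylbutanoate | C=C[C@@H](CSc1ccccc1)[C@@H](OC(=O)[C@H](C)CC)C=O | intermediate
12 | (2S)-2-hydroxy-2-methylbutanedioic acid | OC(=O)C[C@@](O)(C)C(=O)O | starting material
13 | (2S)-2-methylbutane-1,2,4-triol | OCC[C@@](O)(C)CO | intermediate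
14 | 2-[(4S)-2,2,4-trimethyl-1,3-dioxolan-4-yl]ethan-1-ol | OCC[C@@]1(C)COC(C)(C)O1 | intermediate
15 | [(4S)-2,2,4-trimethyl-1,3-dioxolan-4-yl]acetic acid | OC(=O)C[C@@]1(C)COC(C)(C)O1 | intermediate
16 | (4S)-4-benzyl-1,3-oxazolidin-2-one | O=C1N[C@@H](Cc2ccccc2)CO1 | starting material
17 | 2,2-dimethylpropanoic [(4S)-2,2,4-trimethyl-1,3-dioxolan-4-yl]acetic anhydride | CC(C)(C)C(=O)OC(=O)C[C@@]1(C)COC(C)(C)O1 | intermediate
18 | (4S)-4-benzyl-3-{[(4S)-2,2,4-trimethyl-1,3-dioxolan-4-yl]acetyl}-1,3-oxazolidin-2-one | O=C(C[C@@]1(C)COC(C)(C)O1)N1[C@@H](Cc2ccccc2)COC1=O | intermediate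
19 | ethyl (3S)-3-hydroxybutanoate | CCOC(=O)C[C@H](C)O | starting material
20 | prop-2-en-1-yl (3S)-3-hydroxybutanoate | C=CCOC(=O)C[C@H](C)O | intermediate
21 | prop-2-en-1-yl (3S)-3-{[tert-butyl(dimethyl)silyl]oxy}butanoate | C=CCOC(=O)C[C@H](C)O[Si](C)(C)C(C)(C)C | intermediate
22 | ethyl pent-2-ynoate | CCC#CC(=O)OCC | starting material
23 | ethyl (2Z)-3-methylpent-2-enoate | CCOC(=O)/C=C(/C)CC | intermediate
24 | (2Z)-3-methylpent-2-enoic acid | OC(=O)/C=C(/C)CC | intermediate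
25 | dibutylboron Z(O)-enolate of 18 | CCCCB(CCCC)O/C(=C\[C@@]1(C)COC(C)(C)O1)N1[C@@H](Cc2ccccc2)COC1=O | intermediate
26 | (3R,4R,5S,6R)-7-[(4S)-4-benzyl-2-oxo-1,3-oxazolidin-3-yl]-5-hydroxy-7-oxo-3-[(phenylsulfanyl)methyl]-6-[(4S)-2,2,4-trimethyl-1,3-dioxolan-4-yl]hept-1-en-4-yl (2R)-2-methylbutanoate | C=C[C@@H](CSc1ccccc1)[C@@H](OC(=O)[C@H](C)CC)[C@@H](O)[C@H]([C@@]1(C)COC(C)(C)O1)C(=O)N1[C@@H](Cc2ccccc2)COC1=O | intermediate
27 | (3R,4R,5S,6R)-7-[(4S)-4-benzyl-2-oxo-1,3-oxazolidin-3-yl]-7-oxo-3-[(phenylsulfanyl)methyl]-5-[(triethylsilyl)oxy]-6-[(4S)-2,2,4-trimethyl-1,3-dioxolan-4-yl]hept-1-en-4-yl (2R)-2-methylbutanoate | C=C[C@@H](CSc1ccccc1)[C@@H](OC(=O)[C@H](C)CC)[C@@H](O[Si](CC)(CC)CC)[C@H]([C@@]1(C)COC(C)(C)O1)C(=O)N1[C@@H](Cc2ccccc2)COC1=O | intermediate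
28 | (3R,4R,5S,6R)-7-hydroxy-3-[(phenylsulfanyl)methyl]-5-[(triethylsilyl)oxy]-6-[(4S)-2,2,4-trimethyl-1,3-dioxolan-4-yl]hept-1-en-4-yl (2R)-2-methylbutanoate | C=C[C@@H](CSc1ccccc1)[C@@H](OC(=O)[C@H](C)CC)[C@@H](O[Si](CC)(CC)CC)[C@H]([C@@]1(C)COC(C)(C)O1)CO | intermediate
29 | (3R,4R,5S,6R)-7-oxo-3-[(phenylsulfanyl)methyl]-5-[(triethylsilyl)oxy]-6-[(4S)-2,2,4-trimethyl-1,3-dioxolan-4-yl]hept-1-en-4-yl (2R)-2-methylbutanoate | C=C[C@@H](CSc1ccccc1)[C@@H](OC(=O)[C@H](C)CC)[C@@H](O[Si](CC)(CC)CC)[C@H]([C@@]1(C)COC(C)(C)O1)C=O | intermediate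
30 | lithium enolate of 21 | [Li]OC(OCC=C)=C[C@H](C)O[Si](C)(C)C(C)(C)C | intermediate
31 | prop-2-en-1-yl (4R,5S,6R,7R)-2-[(1S)-1-{[tert-butyl(dimethyl)silyl]oxy}ethyl]-3-hydroxy-6-{[(2R)-2-methylbutanoyl]oxy}-7-[(phenylsulfanyl)methyl]-5-[(triethylsilyl)oxy]-4-[(4S)-2,2,4-trimethyl-1,3-dioxolan-4-yl]non-8-enoate (epimers at C2 and C3 of the chain) | C=C[C@@H](CSc1ccccc1)[C@@H](OC(=O)[C@H](C)CC)[C@@H](O[Si](CC)(CC)CC)[C@H]([C@@]1(C)COC(C)(C)O1)C(O)C(C(=O)OCC=C)[C@H](C)O[Si](C)(C)C(C)(C)C | intermediate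
32 | 3-O-methanesulfonate of 31 | C=C[C@@H](CSc1ccccc1)[C@@H](OC(=O)[C@H](C)CC)[C@@H](O[Si](CC)(CC)CC)[C@H]([C@@]1(C)COC(C)(C)O1)C(OS(C)(=O)=O)C(C(=O)OCC=C)[C@H](C)O[Si](C)(C)C(C)(C)C | intermediate
33 | prop-2-en-1-yl (2E,4R,5S,6R,7R)-2-[(1S)-1-{[tert-butyl(dimethyl)silyl]oxy}ethyl]-6-{[(2R)-2-methylbutanoyl]oxy}-7-[(phenylsulfanyl)methyl]-5-[(triethylsilyl)oxy]-4-[(4S)-2,2,4-trimethyl-1,3-dioxolan-4-yl]nona-2,8-dienoate | C=C[C@@H](CSc1ccccc1)[C@@H](OC(=O)[C@H](C)CC)[C@@H](O[Si](CC)(CC)CC)[C@H]([C@@]1(C)COC(C)(C)O1)/C=C(\[C@H](C)O[Si](C)(C)C(C)(C)C)C(=O)OCC=C | intermediate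
34 | prop-2-en-1-yl (2E,4R,5S,6R,7R)-2-[(1S)-1-{[tert-butyl(dimethyl)silyl]oxy}ethyl]-5-hydroxy-6-{[(2R)-2-methylbutanoyl]oxy}-7-[(phenylsulfanyl)methyl]-4-[(4S)-2,2,4-trimethyl-1,3-dioxolan-4-yl]nona-2,8-dienoate | C=C[C@@H](CSc1ccccc1)[C@@H](OC(=O)[C@H](C)CC)[C@@H](O)[C@H]([C@@]1(C)COC(C)(C)O1)/C=C(\[C@H](C)O[Si](C)(C)C(C)(C)C)C(=O)OCC=C | intermediate
35 | (2Z)-3-methylpent-2-enoic 2,4,6-trichlorobenzoic anhydride | O=C(/C=C(/C)CC)OC(=O)c1c(Cl)cc(Cl)cc1Cl | intermediate
36 | prop-2-en-1-yl (2E,4R,5S,6R,7R)-2-[(1S)-1-{[tert-butyl(dimethyl)silyl]oxy}ethyl]-6-{[(2R)-2-methylbutanoyl]oxy}-5-{[(2Z)-3-methylpent-2-enoyl]oxy}-7-[(phenylsulfanyl)methyl]-4-[(4S)-2,2,4-trimethyl-1,3-dioxolan-4-yl]nona-2,8-dienoate | C=C[C@@H](CSc1ccccc1)[C@@H](OC(=O)[C@H](C)CC)[C@@H](OC(=O)/C=C(/C)CC)[C@H]([C@@]1(C)COC(C)(C)O1)/C=C(\[C@H](C)O[Si](C)(C)C(C)(C)C)C(=O)OCC=C | intermediate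
37 | (2E,4R,5S,6R,7R)-2-[(1S)-1-{[tert-butyl(dimethyl)silyl]oxy}ethyl]-6-{[(2R)-2-methylbutanoyl]oxy}-5-{[(2Z)-3-methylpent-2-enoyl]oxy}-7-[(phenylsulfanyl)methyl]-4-[(4S)-2,2,4-trimethyl-1,3-dioxolan-4-yl]nona-2,8-dienoic acid | C=C[C@@H](CSc1ccccc1)[C@@H](OC(=O)[C@H](C)CC)[C@@H](OC(=O)/C=C(/C)CC)[C@H]([C@@]1(C)COC(C)(C)O1)/C=C(\[C@H](C)O[Si](C)(C)C(C)(C)C)C(=O)O | intermediate
38 | Se-phenyl (2E,4R,5S,6R,7R)-2-[(1S)-1-{[tert-butyl(dimethyl)silyl]oxy}ethyl]-6-{[(2R)-2-methylbutanoyl]oxy}-5-{[(2Z)-3-methylpent-2-enoyl]oxy}-7-[(phenylsulfanyl)methyl]-4-[(4S)-2,2,4-trimethyl-1,3-dioxolan-4-yl]nona-2,8-dieneselenoate | C=C[C@@H](CSc1ccccc1)[C@@H](OC(=O)[C@H](C)CC)[C@@H](OC(=O)/C=C(/C)CC)[C@H]([C@@]1(C)COC(C)(C)O1)/C=C(\[C@H](C)O[Si](C)(C)C(C)(C)C)C(=O)[Se]c1ccccc1 | intermediate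
39 | (1R,3aS,4R,5R,6S,7R,7aS)-1-[(1S)-1-{[tert-butyl(dimethyl)silyl]oxy}ethyl]-5-{[(2R)-2-methylbutanoyl]oxy}-2-oxo-4-[(phenylsulfanyl)methyl]-7-[(4S)-2,2,4-trimethyl-1,3-dioxolan-4-yl]octahydro-1H-inden-6-yl (2Z)-3-methylpent-2-enoate | c1ccccc1SC[C@@H]1[C@H]2CC(=O)[C@@H]([C@H](C)O[Si](C)(C)C(C)(C)C)[C@@H]2[C@@H]([C@@]2(C)COC(C)(C)O2)[C@H](OC(=O)/C=C(/C)CC)[C@@H]1OC(=O)[C@H](C)CC | intermediate
40 | S-oxide of 39 (both sulfur epimers) | O=S(c1ccccc1)C[C@@H]1[C@H]2CC(=O)[C@@H]([C@H](C)O[Si](C)(C)C(C)(C)C)[C@@H]2[C@@H]([C@@]2(C)COC(C)(C)O2)[C@H](OC(=O)/C=C(/C)CC)[C@@H]1OC(=O)[C@H](C)CC | intermediate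
41 | (1R,3aS,5R,6S,7R,7aS)-1-[(1S)-1-{[tert-butyl(dimethyl)silyl]oxy}ethyl]-4-methylidene-5-{[(2R)-2-methylbutanoyl]oxy}-2-oxo-7-[(4S)-2,2,4-trimethyl-1,3-dioxolan-4-yl]octahydro-1H-inden-6-yl (2Z)-3-methylpent-2-enoate | C=C1[C@H]2CC(=O)[C@@H]([C@H](C)O[Si](C)(C)C(C)(C)C)[C@@H]2[C@@H]([C@@]2(C)COC(C)(C)O2)[C@H](OC(=O)/C=C(/C)CC)[C@@H]1OC(=O)[C@H](C)CC | intermediate
42 | (1R,3aS,5R,6S,7R,7aS)-7-[(2S)-1,2-dihydroxypropan-2-yl]-1-[(1S)-1-hydroxyethyl]-4-methylidene-5-{[(2R)-2-methylbutanoyl]oxy}-2-oxooctahydro-1H-inden-6-yl (2Z)-3-methylpent-2-enoate | C=C1[C@H]2CC(=O)[C@@H]([C@H](C)O)[C@@H]2[C@@H]([C@@](O)(C)CO)[C@H](OC(=O)/C=C(/C)CC)[C@@H]1OC(=O)[C@H](C)CC | intermediate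
43 | primary 4-methylbenzenesulfonate of 42 | C=C1[C@H]2CC(=O)[C@@H]([C@H](C)O)[C@@H]2[C@@H]([C@@](O)(C)COS(=O)(=O)c2ccc(C)cc2)[C@H](OC(=O)/C=C(/C)CC)[C@@H]1OC(=O)[C@H](C)CC | intermediate
44 | (1R,3aS,5R,6S,7R,7aS)-1-[(1S)-1-hydroxyethyl]-4-methylidene-5-{[(2R)-2-methylbutanoyl]oxy}-7-[(2S)-2-methyloxiran-2-yl]-2-oxooctahydro-1H-inden-6-yl (2Z)-3-methylpent-2-enoate | C=C1[C@H]2CC(=O)[C@@H]([C@H](C)O)[C@@H]2[C@@H]([C@@]2(C)CO2)[C@H](OC(=O)/C=C(/C)CC)[C@@H]1OC(=O)[C@H](C)CC | intermediate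
45 | (1S)-1-[(1R,3aS,5R,6S,7R,7aS)-4-methylidene-5-{[(2R)-2-methylbutanoyl]oxy}-6-{[(2Z)-3-methylpent-2-enoyl]oxy}-7-[(2S)-2-methyloxiran-2-yl]-2-oxooctahydro-1H-inden-1-yl]ethyl acetate | C=C1[C@H]2CC(=O)[C@@H]([C@H](C)OC(C)=O)[C@@H]2[C@@H]([C@@]2(C)CO2)[C@H](OC(=O)/C=C(/C)CC)[C@@H]1OC(=O)[C@H](C)CC | target

## Step count and main risks

Total step count: 29. Longest linear sequence: 21 steps (steps 1–6, then 15–29).

Steps most likely to fail:

1. Step 25. What may go wrong: hydrogen transfer from the stannane to the acyl radical before the slow 6-exo closure, or loss of facial control in the first closure (cis fusion) or in the final hydrogen-atom transfer at C1.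

2. Step 19. What may go wrong: enolisation or retro-aldol of the hindered α-branched aldehyde instead of addition, and β-elimination of the silyloxy group from the ester enolate. Fallback, setting out from 21 and 29 and returning at 33: Horner–Wadsworth–Emmons olefination. Ester 21 is C-phosphorylated (LDA, THF, −78 °C; ClP(OEt)2; then aq. H2O2) to give prop-2-en-1-yl (3S)-3-{[tert-butyl(dimethyl)silyl]oxy}-2-(diethoxyphosphoryl)butanoate F1. F1 is condensed with 29 (LiCl, DBU, MeCN, rt) to give 33 directly, so that 31 and step 20 are bypassed.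

3. Step 28. What may go wrong: sulfonylation of the side-chain secondary hydroxyl, or base-induced retro-aldol, dehydration or epimerisation of the β-hydroxy ketone during ring closure. Fallback, setting out from 41 and returning at 44: the oxirane is closed before the side-chain hydroxyl is freed. Aqueous AcOH (THF, rt) removes only the acetonide of 41 to give the silyl-protected diol F2. Mitsunobu cyclodehydration (PPh3, DIAD, toluene, 0 °C → rt; the primary hydroxyl is activated and the tertiary one closes the ring) gives the silyl-protected epoxide F3. TBAF buffered with AcOH (THF, 0 °C) removes the TBS group to give 44.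

Further compounds

F1 | step 19 | prop-2-en-1-yl (3S)-3-{[tert-butyl(dimethyl)silyl]oxy}-2-(diethoxyphosphoryl)butanoate (C2 epimers) | C=CCOC(=O)C(P(=O)(OCC)OCC)[C@H](C)O[Si](C)(C)C(C)(C)C
F2 | step 28 | (1R,3aS,5R,6S,7R,7aS)-1-[(1S)-1-{[tert-butyl(dimethyl)silyl]oxy}ethyl]-7-[(2S)-1,2-dihydroxypropan-2-yl]-4-methylidene-5-{[(2R)-2-methylbutanoyl]oxy}-2-oxooctahydro-1H-inden-6-yl (2Z)-3-methylpent-2-enoate | C=C1[C@H]2CC(=O)[C@@H]([C@H](C)O[Si](C)(C)C(C)(C)C)[C@@H]2[C@@H]([C@@](O)(C)CO)[C@H](OC(=O)/C=C(/C)CC)[C@@H]1OC(=O)[C@H](C)CC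
F3 | step 28 | (1R,3aS,5R,6S,7R,7aS)-1-[(1S)-1-{[tert-butyl(dimethyl)silyl]oxy}ethyl]-4-methylidene-5-{[(2R)-2-methylbutanoyl]oxy}-7-[(2S)-2-methyloxiran-2-yl]-2-oxooctahydro-1H-inden-6-yl (2Z)-3-methylpent-2-enoate | C=C1[C@H]2CC(=O)[C@@H]([C@H](C)O[Si](C)(C)C(C)(C)C)[C@@H]2[C@@H]([C@@]2(C)CO2)[C@H](OC(=O)/C=C(/C)CC)[C@@H]1OC(=O)[C@H](C)CC
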